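## Retrosynthetic overview

- The route rests on one feature of ring B: the ether oxygen of C8 sits on C4', flanked by the methoxy-bearing carbons C3' and C5'. C3'–C4'–C5' is therefore treated as a masked 2-oxycyclohexane-1,3-dione, and the crowded C4'–O bond is made on a carbenoid carbon, not on a 2,6-dimethoxyarene.
- Disconnections, backwards: C9–O–Si; C1'–allyl (Pd coupling of an aryl boronate from sterically controlled C–H borylation); aromatisation of ring B (enol methylation, dehydrogenation, phenol methylation); C4'–O by carbenoid O–H insertion.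
- The alcohol partner comes from (S)-glycidol, which supplies the C8 stereocentre, and the 3,4,5-trimethoxyphenyl Grignard reagent. The carbenoid partner comes from cyclohexane-1,3-dione by diazo transfer.
- Ring order: ring A is bought; the carbocycle of ring B is bought as the dione and becomes aromatic only after the key step; no ring is closed anywhere.

Key step: step 4

Remark on the chemistry: dione 8 is drawn as the diketo tautomer but is assumed to exist mainly as its enol (3-hydroxy-2-alkoxycyclohex-2-en-1-one), the form that is methylated in step 5.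

## Route

Step 1
Reactants: 1 (S)-glycidol
Product: 2 triisopropyl{[(2R)-oxiran-2-yl]methoxy}silane
Conditions: iPr3SiCl, imidazole, DMAP (cat.), CH2Cl2, 0 °C → rt
Reagents that add atoms: triisopropylsilyl chloride, CC(C)[Si](Cl)(C(C)C)C(C)C
Why: Imidazole-promoted silylation of the primary alcohol leaves the epoxide and its stereocentre untouched, the descriptor changing from S to R only because the CH2OSi arm now outranks the ring CH2.

Step 2
Reactants: 2 silyl glycidyl ether; 3 5-bromo-1,2,3-trimethoxybenzene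
Product: 5 (2R)-1-(3,4,5-trimethoxyphenyl)-3-[(triisopropylsilyl)oxy]propan-2-ol, via 3,4,5-trimethoxyphenylmagnesium bromide 4 (not isolated)
Conditions: 3, Mg, THF, reflux; then CuI (10 mol %), 2, THF, −30 → 0 °C; aq NH4Cl
Reagents that add atoms: none
Why: Copper-catalysed Grignard opening of a terminal epoxide occurs by SN2 attack at the unsubstituted CH2, so the C–O stereocentre (future C8) is not involved and is carried over unchanged as (R).

Step 3
Reactants: 6 cyclohexane-1,3-dione
Product: 7 2-diazocyclohexane-1,3-dione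
Conditions: 4-acetamidobenzenesulfonyl azide, Et3N, MeCN, 0 °C → rt
Reagents that add atoms: 4-acetamidobenzenesulfonyl azide, CC(=O)Nc1ccc(cc1)S(=O)(=O)N=[N+]=[N-]
Why: Regitz diazo transfer to the acidic methylene between the two carbonyls is the standard entry to cyclic 2-diazo-1,3-diones.

Step 4
Reactants: 5 (R)-alcohol; 7 2-diazocyclohexane-1,3-dione
Product: 8 2-({(2R)-1-(3,4,5-trimethoxyphenyl)-3-[(triisopropylsilyl)oxy]propan-2-yl}oxy)cyclohexane-1,3-dione
Conditions: Rh2(OAc)4 (2 mol %), PhF, 60 °C, 7 (1.3 equiv) added slowly by syringe pump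
Reagents that add atoms: none
Why: Rh2(OAc)4, a divalent rhodium dimer, expels N2 from 7 to give an electrophilic acceptor/acceptor carbenoid, the hydroxyl oxygen of 5 adds to its carbon to form an oxonium ylide, and proton transfer releases 8 as its enol; this is the rhodium-catalysed O–H insertion of cyclic 2-diazo-1,3-diones into alcohols. The step forms only the C4'–O bond, closes no ring and creates no stereocentre. C8 keeps the (R) configuration from glycidol because its C–O bond is never broken. The selectivity needed is O–H insertion over attack of the carbenoid on ring A, over insertion into the enolic O–H of 8 as it builds up, and over Wolff ring contraction. It is secured by the single free hydroxyl of 5 (C9 is silylated), by both ring A C–H bonds lying between two substituents, by the lower nucleophilicity of the hydrogen-bonded vinylogous acid 8, and by slow addition of 7 at moderate temperature so that the carbenoid always meets an excess of alcohol. The carbenoid carbon is planar and flanked only by two carbonyls, so the secondary alcohol reaches it far more easily than it would reach a 2,6-dimethoxyaryl–metal centre in a C–O cross-coupling.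

Step 5
Reactants: 8 2-alkoxycyclohexane-1,3-dione
Product: 9 3-methoxy-2-({(2R)-1-(3,4,5-trimethoxyphenyl)-3-[(triisopropylsilyl)oxy]propan-2-yl}oxy)cyclohex-2-en-1-one
Conditions: Me2SO4, K2CO3, acetone, reflux
Reagents that add atoms: dimethyl sulfate, COS(=O)(=O)OC
Why: O-alkylation of the enolate of the symmetric cyclic 1,3-dione with a hard electrophile gives a single vinylogous ester, fixing one carbonyl as a future ring B methoxy group under basic conditions that the silyl ether tolerates.

Step 6
Reactants: 9 vinylogous ester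
Product: 14 3-methoxy-2-({(2R)-1-(3,4,5-trimethoxyphenyl)-3-[(triisopropylsilyl)oxy]propan-2-yl}oxy)phenol, via lithium dienolate 10 (not isolated), via 6-phenylselanyl enone 11 (not isolated), via selenoxide 12 (not isolated), via cyclohexa-2,5-dienone tautomer 13 (not isolated)
Conditions: LiN(iPr)2, THF, −78 °C; PhSeCl, −78 °C; then pyridine, 30% H2O2, 0 °C → rt
Reagents that add atoms: none
Why: Kinetic α'-deprotonation of the vinylogous ester, selenenylation and selenoxide syn-elimination (Reich dehydrogenation) give the cross-conjugated dienone, which tautomerises to the phenol with aromatisation as the driving force, the selenium-bearing carbon being only a transient stereocentre.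

Step 7
Reactants: 14 phenol
Product: 15 1,3-dimethoxy-2-({(2R)-1-(3,4,5-trimethoxyphenyl)-3-[(triisopropylsilyl)oxy]propan-2-yl}oxy)benzene
Conditions: MeI, K2CO3, acetone, reflux
Reagents that add atoms: iodomethane, CI
Why: Williamson methylation of the phenoxide completes the 3',5'-dimethoxy pattern of ring B and touches no other group.

Step 8
Reactants: 15 ring B dimethyl ether
Product: 16 2-[3,5-dimethoxy-4-({(2R)-1-(3,4,5-trimethoxyphenyl)-3-[(triisopropylsilyl)oxy]propan-2-yl}oxy)phenyl]-4,4,5,5-tetramethyl-1,3,2-dioxaborolane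
Conditions: [Ir(OMe)(cod)]2 (1.5 mol %), dtbpy (3 mol %), B2pin2 (1.0 equiv), THF, 80 °C
Reagents that add atoms: bis(pinacolato)diboron, CC1(C)OB(OC1(C)C)B1OC(C)(C)C(C)(C)O1
Why: Iridium-catalysed aromatic C–H borylation is governed by sterics, and C1'–H is the only aryl C–H with no ortho substituent, since both ring A C–H bonds lie between two substituents and the silyl group carries no aryl C–H.

Step 9
Reactants: 16 aryl pinacol boronate; 17 allyl bromide
Product: 18 {(2R)-2-[2,6-dimethoxy-4-(prop-2-en-1-yl)phenoxy]-3-(3,4,5-trimethoxyphenyl)propoxy}triisopropylsilane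
Conditions: Pd(PPh3)4 (5 mol %), CsF, THF, reflux
Reagents that add atoms: none
Why: Suzuki–Miyaura-type coupling, in which allyl bromide adds oxidatively to zerovalent palladium, the fluoride-activated boronate transmetalates and reductive elimination forms the C1'–allyl bond, the unsubstituted allyl unit posing no regiochemical question.

Step 10
Reactants: 18 silyl-protected target
Product: 19 (2R)-2-[2,6-dimethoxy-4-(prop-2-en-1-yl)phenoxy]-3-(3,4,5-trimethoxyphenyl)propan-1-ol (CNP0175911.1)
Conditions: Bu4NF, THF, 0 °C → rt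
Reagents that add atoms: none
Why: Fluoride cleaves the Si–O bond through formation of the strong Si–F bond and frees the C9 hydroxyl without affecting the aryl ethers, the allyl group or C8.

## Compound list

1 | (S)-glycidol [(2S)-oxiran-2-ylmethanol] | OC[C@H]1CO1 | starting material
2 | triisopropyl{[(2R)-oxiran-2-yl]methoxy}silane | CC(C)[Si](C(C)C)(C(C)C)OC[C@H]1CO1 | intermediate
3 | 5-bromo-1,2,3-trimethoxybenzene | COc1cc(Br)cc(OC)c1OC | starting material
4 | 3,4,5-trimethoxyphenylmagnesium bromide | COc1cc([Mg]Br)cc(OC)c1OC | intermediate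
5 | (2R)-1-(3,4,5-trimethoxyphenyl)-3-[(triisopropylsilyl)oxy]propan-2-ol | O[C@@H](CO[Si](C(C)C)(C(C)C)C(C)C)Cc1cc(OC)c(OC)c(OC)c1 | intermediate
6 | cyclohexane-1,3-dione | O=C1CCCC(=O)C1 | starting material
7 | 2-diazocyclohexane-1,3-dione | O=C1CCCC(=O)C1=[N+]=[N-] | intermediate
8 | 2-({(2R)-1-(3,4,5-trimethoxyphenyl)-3-[(triisopropylsilyl)oxy]propan-2-yl}oxy)cyclohexane-1,3-dione | O=C1CCCC(=O)C1O[C@@H](CO[Si](C(C)C)(C(C)C)C(C)C)Cc1cc(OC)c(OC)c(OC)c1 | intermediate
9 | 3-methoxy-2-({(2R)-1-(3,4,5-trimethoxyphenyl)-3-[(triisopropylsilyl)oxy]propan-2-yl}oxy)cyclohex-2-en-1-one | COC1=C(O[C@@H](CO[Si](C(C)C)(C(C)C)C(C)C)Cc2cc(OC)c(OC)c(OC)c2)C(=O)CCC1 | intermediate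
10 | lithium 5-methoxy-6-({(2R)-1-(3,4,5-trimethoxyphenyl)-3-[(triisopropylsilyl)oxy]propan-2-yl}oxy)cyclohexa-1,5-dien-1-olate | COC1=C(O[C@@H](CO[Si](C(C)C)(C(C)C)C(C)C)Cc2cc(OC)c(OC)c(OC)c2)C(O[Li])=CCC1 | intermediate
11 | 3-methoxy-6-(phenylselanyl)-2-({(2R)-1-(3,4,5-trimethoxyphenyl)-3-[(triisopropylsilyl)oxy]propan-2-yl}oxy)cyclohex-2-en-1-one (both C6 epimers) | COC1=C(O[C@@H](CO[Si](C(C)C)(C(C)C)C(C)C)Cc2cc(OC)c(OC)c(OC)c2)C(=O)C([Se]c2ccccc2)CC1 | intermediate
12 | 6-(benzeneseleninyl)-3-methoxy-2-({(2R)-1-(3,4,5-trimethoxyphenyl)-3-[(triisopropylsilyl)oxy]propan-2-yl}oxy)cyclohex-2-en-1-one | COC1=C(O[C@@H](CO[Si](C(C)C)(C(C)C)C(C)C)Cc2cc(OC)c(OC)c(OC)c2)C(=O)C([Se](=O)c2ccccc2)CC1 | intermediate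
13 | 3-methoxy-2-({(2R)-1-(3,4,5-trimethoxyphenyl)-3-[(triisopropylsilyl)oxy]propan-2-yl}oxy)cyclohexa-2,5-dien-1-one | COC1=C(O[C@@H](CO[Si](C(C)C)(C(C)C)C(C)C)Cc2cc(OC)c(OC)c(OC)c2)C(=O)C=CC1 | intermediate
14 | 3-methoxy-2-({(2R)-1-(3,4,5-trimethoxyphenyl)-3-[(triisopropylsilyl)oxy]propan-2-yl}oxy)phenol | COc1cccc(O)c1O[C@@H](CO[Si](C(C)C)(C(C)C)C(C)C)Cc1cc(OC)c(OC)c(OC)c1 | intermediate
15 | 1,3-dimethoxy-2-({(2R)-1-(3,4,5-trimethoxyphenyl)-3-[(triisopropylsilyl)oxy]propan-2-yl}oxy)benzene | COc1cccc(OC)c1O[C@@H](CO[Si](C(C)C)(C(C)C)C(C)C)Cc1cc(OC)c(OC)c(OC)c1 | intermediate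
16 | 2-[3,5-dimethoxy-4-({(2R)-1-(3,4,5-trimethoxyphenyl)-3-[(triisopropylsilyl)oxy]propan-2-yl}oxy)phenyl]-4,4,5,5-tetramethyl-1,3,2-dioxaborolane | COc1cc(B2OC(C)(C)C(C)(C)O2)cc(OC)c1O[C@@H](CO[Si](C(C)C)(C(C)C)C(C)C)Cc1cc(OC)c(OC)c(OC)c1 | intermediate
17 | allyl bromide (3-bromoprop-1-ene) | C=CCBr | starting material
18 | {(2R)-2-[2,6-dimethoxy-4-(prop-2-en-1-yl)phenoxy]-3-(3,4,5-trimethoxyphenyl)propoxy}triisopropylsilane | C=CCc1cc(OC)c(O[C@@H](CO[Si](C(C)C)(C(C)C)C(C)C)Cc2cc(OC)c(OC)c(OC)c2)c(OC)c1 | intermediate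
19 | (2R)-2-[2,6-dimethoxy-4-(prop-2-en-1-yl)phenoxy]-3-(3,4,5-trimethoxyphenyl)propan-1-ol | C=CCc1cc(OC)c(O[C@@H](CO)Cc2cc(OC)c(OC)c(OC)c2)c(OC)c1 | target

## Step count and risks

Total step count: 10. Longest linear sequence: 9 steps (1 → 2 → 5 → 8 → 9 → 14 → 15 → 16 → 18 → 19); step 3 is a one-step side branch.

Steps most likely to fail:

1. Step 4. With only about one equivalent of a secondary alcohol, the carbenoid may be diverted into insertion into the enolic O–H of the product as it accumulates, into attack on electron-rich ring A, or into ring contraction, leaving much of the alcohol unconverted. The fallback sets out from 5 and makes the ether by double inversion. Mitsunobu esterification with 4-nitrobenzoic acid (PPh3, DIAD, THF) should invert C8 and give (2S)-1-(3,4,5-trimethoxyphenyl)-3-[(triisopropylsilyl)oxy]propan-2-yl 4-nitrobenzoate F1. Methanolysis (K2CO3, MeOH) gives (2S)-1-(3,4,5-trimethoxyphenyl)-3-[(triisopropylsilyl)oxy]propan-2-ol F2. A second Mitsunobu reaction of F2 with commercial 4-allyl-2,6-dimethoxyphenol (PPh3, DIAD, toluene) inverts C8 again and leads directly to 18, where the route is rejoined before step 10.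

2. Step 6. Deprotonation may occur in part at the γ position and not at the α' position, and the electron-rich phenol may be oxidised further by the selenium oxidants and H2O2 before it is quenched. The fallback sets out from 9 and replaces the selenoxide elimination by a palladium-mediated dehydrosilylation (Saegusa–Ito oxidation). Lithium dienolate 10 is trapped with Me3SiCl to give {[5-methoxy-6-({(2R)-1-(3,4,5-trimethoxyphenyl)-3-[(triisopropylsilyl)oxy]propan-2-yl}oxy)cyclohexa-1,5-dien-1-yl]oxy}trimethylsilane F3. Treatment of F3 with Pd(OAc)2 in MeCN at rt should give dienone 13, which tautomerises to phenol 14, where the route is rejoined.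

3. Step 9. Transmetalation of the pinacol boronate may be slow, so that protodeboronation and biaryl formation compete, and palladium hydride may move the allyl double bond into conjugation with ring B. The fallback sets out from 16 and reverses the polarity of the coupling. Oxidation (NaBO3·4H2O, THF/H2O, rt) gives 3,5-dimethoxy-4-({(2R)-1-(3,4,5-trimethoxyphenyl)-3-[(triisopropylsilyl)oxy]propan-2-yl}oxy)phenol F4. Triflation (Tf2O, pyridine, CH2Cl2, 0 °C) gives 3,5-dimethoxy-4-({(2R)-1-(3,4,5-trimethoxyphenyl)-3-[(triisopropylsilyl)oxy]propan-2-yl}oxy)phenyl trifluoromethanesulfonate F5. Stille coupling of F5 with allyltributylstannane (Pd(PPh3)4, LiCl, DMF, 90 °C) gives 18, where the route is rejoined.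

## Further compounds

F1 | step 4 | (2S)-1-(3,4,5-trimethoxyphenyl)-3-[(triisopropylsilyl)oxy]propan-2-yl 4-nitrobenzoate | O=C(O[C@H](CO[Si](C(C)C)(C(C)C)C(C)C)Cc1cc(OC)c(OC)c(OC)c1)c1ccc(cc1)[N+](=O)[O-]
F2 | step 4 | (2S)-1-(3,4,5-trimethoxyphenyl)-3-[(triisopropylsilyl)oxy]propan-2-ol | O[C@H](CO[Si](C(C)C)(C(C)C)C(C)C)Cc1cc(OC)c(OC)c(OC)c1
F3 | step 6 | {[5-methoxy-6-({(2R)-1-(3,4,5-trimethoxyphenyl)-3-[(triisopropylsilyl)oxy]propan-2-yl}oxy)cyclohexa-1,5-dien-1-yl]oxy}trimethylsilane | COC1=C(O[C@@H](CO[Si](C(C)C)(C(C)C)C(C)C)Cc2cc(OC)c(OC)c(OC)c2)C(O[Si](C)(C)C)=CCC1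
F4 | step 9 | 3,5-dimethoxy-4-({(2R)-1-(3,4,5-trimethoxyphenyl)-3-[(triisopropylsilyl)oxy]propan-2-yl}oxy)phenol | COc1cc(O)cc(OC)c1O[C@@H](CO[Si](C(C)C)(C(C)C)C(C)C)Cc1cc(OC)c(OC)c(OC)c1
F5 | step 9 | 3,5-dimethoxy-4-({(2R)-1-(3,4,5-trimethoxyphenyl)-3-[(triisopropylsilyl)oxy]propan-2-yl}oxy)phenyl trifluoromethanesulfonate | COc1cc(OS(=O)(=O)C(F)(F)F)cc(OC)c1O[C@@H](CO[Si](C(C)C)(C(C)C)C(C)C)Cc1cc(OC)c(OC)c(OC)c1
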